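**Retrosynthetic overview**
- The route rests on the benzene ring: CO2H at C1, OH at C4 (para), alkyl chains at C3 and C5, H at C2 and C6. This is the pattern left when a 3-alkyl-5-carboxy-2-pyrone and an oxygen-substituted alkyne combine and lose CO2.
- Key disconnection: ring bonds C3–C4 and C5–C6, made by a formal inverse-demand [4+2] reaction of the 3-allyl coumalate with the silyl ynol ether, followed by retro-[4+2] loss of CO2. The benzene ring is the only ring and is formed in that step.
- Pyrone: coumalic acid, silylethyl ester, C3 bromination, Stille allylation. Alkyne: (S)-hydroxy ester, iodide, propargylation with lithiated 1-(trimethylsilyl)propyne, acetylide oxidation to the ynolate, O-silylation.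
- After the ring: the allyl group becomes the (E)-4-hydroxy-3-methylbut-2-enyl chain by cross-metathesis with methacrolein and 1,2-reduction. The C5 chain is taken to the aldehyde, alkenylated by a chromium-mediated reaction, oxidised to the enone, and all silicon groups are removed with fluoride.

Key step: step 10

Remark on the chemistry: lactone 18 and carbinol 30 form as diastereomer mixtures at centres that are destroyed in the same or the next step and are written without descriptors there; bromine adduct 4 is taken to be the 3,6-dibromide (a 3,4-adduct would eliminate to the same bromopyrone); the cyclopentadienyl rings of 27 are written σ-bonded in its SMILES.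

**Route**

Step 1
Reactants: 1 coumalic acid
Product: 3 2-(trimethylsilyl)ethyl 2-oxo-2H-pyran-5-carboxylate, via coumalyl chloride 2 (not isolated)
Conditions: (COCl)2, DMF (cat.), CH2Cl2, rt; then Me3SiCH2CH2OH, 2,6-lutidine, CH2Cl2, 0 °C
Reagents that add atoms: 2-(trimethylsilyl)ethanol, OCC[Si](C)(C)C
Why: Esterification through the acid chloride avoids nucleophilic catalysts that open the pyrone and installs a fluoride-cleavable ester that should survive every later step.

Step 2
Reactants: 3 2-(trimethylsilyl)ethyl 2-oxo-2H-pyran-5-carboxylate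
Product: 5 2-(trimethylsilyl)ethyl 3-bromo-2-oxo-2H-pyran-5-carboxylate, via 3,6-dibromide 4 (not isolated)
Conditions: Br2, CH2Cl2, 0 °C to rt; then Et3N, 0 °C
Reagents that add atoms: bromine, BrBr
Why: Electrophilic bromination by addition–elimination, in which C3 is the only free nucleophilic position of the 5-acyl-2-pyrone and Et3N removes HBr by 1,4-elimination to restore the pyrone without exposing the silylethyl ester to free acid.

Step 3
Reactants: 5 2-(trimethylsilyl)ethyl 3-bromo-2-oxo-2H-pyran-5-carboxylate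
Product: 6 2-(trimethylsilyl)ethyl 3-allyl-2-oxo-2H-pyran-5-carboxylate
Conditions: allylSnBu3, Pd(PPh3)4 (5 mol%), CuI (10 mol%), toluene, 80 °C
Reagents that add atoms: allyltributylstannane, C=CC[Sn](CCCC)(CCCC)CCCC
Why: Stille cross-coupling, in which the electron-poor C3–Br bond adds readily to zerovalent palladium and the allyl group is transferred from tin under neutral conditions that leave lactone and ester intact.

Step 4
Reactants: 7 methyl (S)-3-hydroxy-2-methylpropanoate
Product: 8 methyl (S)-3-(tert-butyldimethylsilyloxy)-2-methylpropanoate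
Conditions: t-BuMe2SiCl, imidazole, CH2Cl2, 0 °C to rt
Reagents that add atoms: tert-butyldimethylsilyl chloride, CC(C)(C)[Si](C)(C)Cl
Why: Silyl ether formation at the only hydroxyl under weakly basic conditions that do not enolise the ester.

Step 5
Reactants: 8 methyl (S)-3-(tert-butyldimethylsilyloxy)-2-methylpropanoate
Product: 9 (R)-3-(tert-butyldimethylsilyloxy)-2-methylpropan-1-ol
Conditions: i-Bu2AlH, CH2Cl2, −78 to 0 °C; aq. potassium sodium tartrate
Reagents that add atoms: none
Why: Hydride reduction of the ester to the primary alcohol at low temperature leaves the stereocentre untouched (the descriptor changes only because the priorities change).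

Step 6
Reactants: 9 (R)-3-(tert-butyldimethylsilyloxy)-2-methylpropan-1-ol
Product: 10 (S)-tert-butyl(3-iodo-2-methylpropoxy)dimethylsilane
Conditions: I2, PPh3, imidazole, CH2Cl2, 0 °C to rt
Reagents that add atoms: iodine, II
Why: Appel-type iodination replaces the primary hydroxyl by SN2 displacement at the CH2 carbon, one atom away from the stereocentre.

Step 7
Reactants: 10 (S)-tert-butyl(3-iodo-2-methylpropoxy)dimethylsilane; 11 1-(trimethylsilyl)propyne
Product: 13 (R)-tert-butyldimethyl{[2-methyl-6-(trimethylsilyl)hex-5-yn-1-yl]oxy}silane, via 3-lithio-1-(trimethylsilyl)propyne 12 (not isolated)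
Conditions: 11, n-BuLi, THF, −78 to −20 °C; then 10, DMPU, −78 °C to rt
Reagents that add atoms: none
Why: Propargylic alkylation, in which the lithiated silylpropyne reacts as a propargyl nucleophile with the primary iodide (SN2) and the silyl group blocks the alkyne terminus and suppresses allenyl products.

Step 8
Reactants: 13 (R)-tert-butyldimethyl{[2-methyl-6-(trimethylsilyl)hex-5-yn-1-yl]oxy}silane
Product: 14 (R)-tert-butyldimethyl[(2-methylhex-5-yn-1-yl)oxy]silane
Conditions: K2CO3, MeOH, rt
Reagents that add atoms: none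
Why: Methoxide-mediated protodesilylation cleaves the alkynyl C–Si bond, while the primary silyl ether is stable to K2CO3 in methanol.

Step 9
Reactants: 14 (R)-tert-butyldimethyl[(2-methylhex-5-yn-1-yl)oxy]silane
Product: 17 (R)-6-(tert-butyldimethylsilyloxy)-5-methyl-1-(triisopropylsilyloxy)hex-1-yne, via lithium acetylide 15 (not isolated), via lithium ynolate 16 (not isolated)
Conditions: n-BuLi, THF, −78 °C; then LiOOt-Bu (from t-BuOOH and LiN(SiMe3)2), THF, −78 to 0 °C; then i-Pr3SiOTf, −78 to 0 °C
Reagents that add atoms: tert-butyl hydroperoxide, CC(C)(C)OO; triisopropylsilyl trifluoromethanesulfonate, CC(C)[Si](C(C)C)(C(C)C)OS(=O)(=O)C(F)(F)F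
Why: Electrophilic oxygen transfer from lithium tert-butyl peroxide to the lithium acetylide gives the lithium ynolate, which the bulky silyl triflate traps on oxygen, a known route to 1-siloxyalkynes.

Step 10
Reactants: 6 2-(trimethylsilyl)ethyl 3-allyl-2-oxo-2H-pyran-5-carboxylate; 17 (R)-6-(tert-butyldimethylsilyloxy)-5-methyl-1-(triisopropylsilyloxy)hex-1-yne
Product: 19 2-(trimethylsilyl)ethyl 3-allyl-5-[(R)-4-(tert-butyldimethylsilyloxy)-3-methylbutyl]-4-(triisopropylsilyloxy)benzoate, via bicyclic lactone 18 (not isolated)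
Conditions: AgN(SO2CF3)2 (5 mol%), 4 Å molecular sieves, CH2Cl2, 0 °C to rt, then 40 °C
Reagents that add atoms: none
Why: Proposed new method: the silyl ynol ether is the electron-rich 2π partner and the coumalate the electron-poor diene, so bond formation is asynchronous: the alkyl-bearing, nucleophilic β-carbon of the ynol ether adds to pyrone C6, which is conjugated to both the ester and the lactone carbonyl, and the resulting dienolate closes from C3 onto the silyl ketenium carbon, the silver salt serving as a mild Lewis acid so that this happens at room temperature. The closest known reactions are the inverse-demand Diels–Alder and decarboxylation sequences of coumalate esters with ynamines, ketene acetals and enol ethers, and the silver-triflimide-catalysed formal cycloadditions of siloxyalkynes with electron-poor alkenes and 1,2-diazines. The benzene ring is closed by an intermolecular [4+2] annulation across pyrone C3 and C6 (second bond: six-membered closure of C3 onto the ketenium carbon) to give the 2-oxabicyclo[2.2.2]octa-5,7-dien-3-one 18, whose retro-[4+2] loss of CO2 should deliver the arene directly at the oxidation level of the phenol silyl ether. No stereocentre is created in 19, since the two bridgehead centres of 18 vanish on aromatisation and the remote (R)-methyl centre and the allyl group are spectators. The step needs regioselectivity (oxygen para to the ester and between the two alkyl groups), which the polarity match between the ynol ether β-carbon and C6 secures, and preference for [4+2] over [2+2] closure at C5, which the irreversible loss of CO2 should drain toward the arene. Working at or near room temperature keeps the siloxyalkyne below the temperature of its 1,3-silyl shift to a silylketene.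

Step 11
Reactants: 19 2-(trimethylsilyl)ethyl 3-allyl-5-[(R)-4-(tert-butyldimethylsilyloxy)-3-methylbutyl]-4-(triisopropylsilyloxy)benzoate; 20 methacrolein
Product: 21 2-(trimethylsilyl)ethyl 3-[(R)-4-(tert-butyldimethylsilyloxy)-3-methylbutyl]-5-[(E)-3-methyl-4-oxobut-2-en-1-yl]-4-(triisopropylsilyloxy)benzoate
Conditions: 20 (5 equiv), second-generation Hoveyda–Grubbs catalyst [(H2IMes)Cl2Ru=CH(C6H4-2-Oi-Pr)] (5 mol%), CH2Cl2, 40 °C
Reagents that add atoms: none
Why: Olefin cross-metathesis of the terminal alkene with an excess of a 1,1-disubstituted enal that does not homodimerise should give the trisubstituted enal with (E)-geometry, the formyl group ending trans to the larger substituent.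

Step 12
Reactants: 21 the (E)-enal
Product: 22 2-(trimethylsilyl)ethyl 3-[(R)-4-(tert-butyldimethylsilyloxy)-3-methylbutyl]-5-[(E)-4-hydroxy-3-methylbut-2-en-1-yl]-4-(triisopropylsilyloxy)benzoate
Conditions: NaBH4, CeCl3·7H2O, MeOH, −20 °C
Reagents that add atoms: none
Why: Luche 1,2-reduction converts the enal into the allylic alcohol without touching the benzoate ester or the alkene geometry.

Step 13
Reactants: 22 the (E)-allylic alcohol
Product: 23 2-(trimethylsilyl)ethyl 3-[(E)-4-(tert-butyldiphenylsilyloxy)-3-methylbut-2-en-1-yl]-5-[(R)-4-(tert-butyldimethylsilyloxy)-3-methylbutyl]-4-(triisopropylsilyloxy)benzoate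
Conditions: t-BuPh2SiCl, imidazole, CH2Cl2, rt
Reagents that add atoms: tert-butyldiphenylsilyl chloride, CC(C)(C)[Si](Cl)(c1ccccc1)c1ccccc1
Why: Silyl ether formation at the only free hydroxyl with an acid-stable group, chosen so that the primary tert-butyldimethylsilyl ether can be removed selectively next.

Step 14
Reactants: 23 the tris-silyl ether
Product: 24 2-(trimethylsilyl)ethyl 3-[(E)-4-(tert-butyldiphenylsilyloxy)-3-methylbut-2-en-1-yl]-5-[(R)-4-hydroxy-3-methylbutyl]-4-(triisopropylsilyloxy)benzoate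
Conditions: camphorsulfonic acid (10 mol%), MeOH/CH2Cl2 (1:1), 0 °C
Reagents that add atoms: none
Why: Acid-catalysed methanolysis of a silyl ether, in which the primary alkyl tert-butyldimethylsilyl ether is far more labile than the tert-butyldiphenylsilyl ether and the aryl triisopropylsilyl ether.

Step 15
Reactants: 25 2-methylbut-3-yn-2-ol
Product: 26 triethyl[(2-methylbut-3-yn-2-yl)oxy]silane
Conditions: Et3SiOTf, 2,6-lutidine, CH2Cl2, 0 °C
Reagents that add atoms: triethylsilyl trifluoromethanesulfonate, CC[Si](CC)(CC)OS(=O)(=O)C(F)(F)F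
Why: Silylation of a tertiary alcohol with a reactive silyl triflate and a hindered base.

Step 16
Reactants: 26 triethyl[(2-methylbut-3-yn-2-yl)oxy]silane
Product: 28 (E)-triethyl[(4-iodo-2-methylbut-3-en-2-yl)oxy]silane, via alkenylzirconocene chloride 27 (not isolated)
Conditions: Cp2Zr(H)Cl, THF, rt; then I2, 0 °C
Reagents that add atoms: iodine, II
Why: Hydrozirconation adds Zr–H syn across the terminal alkyne with zirconium at the unhindered terminus, and iodinolysis with retention gives the (E)-vinyl iodide.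

Step 17
Reactants: 24 the primary alcohol
Product: 29 2-(trimethylsilyl)ethyl 3-[(E)-4-(tert-butyldiphenylsilyloxy)-3-methylbut-2-en-1-yl]-5-[(R)-3-methyl-4-oxobutyl]-4-(triisopropylsilyloxy)benzoate
Conditions: Dess–Martin periodinane, NaHCO3, CH2Cl2, 0 °C to rt; used crude
Reagents that add atoms: none
Why: Dess–Martin oxidation to the aldehyde under buffered, non-basic conditions should not epimerise the α-methyl stereocentre.

Step 18
Reactants: 29 the (R)-aldehyde; 28 (E)-triethyl[(4-iodo-2-methylbut-3-en-2-yl)oxy]silane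
Product: 30 2-(trimethylsilyl)ethyl 3-[(E)-4-(tert-butyldiphenylsilyloxy)-3-methylbut-2-en-1-yl]-5-[(3R,5E)-4-hydroxy-3,7-dimethyl-7-(triethylsilyloxy)oct-5-en-1-yl]-4-(triisopropylsilyloxy)benzoate (mixture at C4 of the chain)
Conditions: CrCl2 (5 equiv), NiCl2 (2 mol%), DMSO, rt
Reagents that add atoms: none
Why: Nozaki–Hiyama–Kishi reaction, in which nickel-catalysed formation of the alkenylchromium species and its addition to the aldehyde proceed with retention of alkene geometry and without enolising the α-stereogenic aldehyde, the carbinol configuration being irrelevant because it is oxidised next.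

Step 19
Reactants: 30 the allylic alcohol mixture
Product: 31 2-(trimethylsilyl)ethyl 3-[(E)-4-(tert-butyldiphenylsilyloxy)-3-methylbut-2-en-1-yl]-5-[(3R,5E)-3,7-dimethyl-4-oxo-7-(triethylsilyloxy)oct-5-en-1-yl]-4-(triisopropylsilyloxy)benzoate
Conditions: Dess–Martin periodinane, NaHCO3, CH2Cl2, 0 °C
Reagents that add atoms: none
Why: Dess–Martin oxidation of the secondary allylic alcohol converges both carbinol epimers on the (E)-enone under buffered conditions that leave the α-methyl centre alone.

Step 20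
Reactants: 31 the fully protected enone
Product: 32 4-hydroxy-3-[(E)-4-hydroxy-3-methylbut-2-en-1-yl]-5-[(3R,5E)-7-hydroxy-3,7-dimethyl-4-oxooct-5-en-1-yl]benzoic acid (CNP0120226.1)
Conditions: Bu4NF (8 equiv), AcOH (4 equiv), THF, 0 °C to rt; aq. NH4Cl
Reagents that add atoms: none
Why: Fluoride-induced global desilylation cleaves the aryl, primary and tertiary silyl ethers and fragments the 2-(trimethylsilyl)ethyl ester by β-elimination, with acetic acid buffering to protect the epimerisable α-methyl enone.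

**Compound list**
1 | coumalic acid | O=C(O)C1=COC(=O)C=C1 | starting material
2 | coumalyl chloride | O=C(Cl)C1=COC(=O)C=C1 | intermediate
3 | 2-(trimethylsilyl)ethyl 2-oxo-2H-pyran-5-carboxylate | O=C(OCC[Si](C)(C)C)C1=COC(=O)C=C1 | intermediate
4 | 2-(trimethylsilyl)ethyl 3,6-dibromo-2-oxo-3,6-dihydro-2H-pyran-5-carboxylate | O=C1OC(Br)C(C(=O)OCC[Si](C)(C)C)=CC1Br | intermediate
5 | 2-(trimethylsilyl)ethyl 3-bromo-2-oxo-2H-pyran-5-carboxylate | O=C1OC=C(C(=O)OCC[Si](C)(C)C)C=C1Br | intermediate
6 | 2-(trimethylsilyl)ethyl 3-allyl-2-oxo-2H-pyran-5-carboxylate | C=CCC1=CC(C(=O)OCC[Si](C)(C)C)=COC1=O | intermediate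
7 | methyl (S)-3-hydroxy-2-methylpropanoate | COC(=O)[C@@H](C)CO | starting material
8 | methyl (S)-3-(tert-butyldimethylsilyloxy)-2-methylpropanoate | COC(=O)[C@@H](C)CO[Si](C)(C)C(C)(C)C | intermediate
9 | (R)-3-(tert-butyldimethylsilyloxy)-2-methylpropan-1-ol | OC[C@@H](C)CO[Si](C)(C)C(C)(C)C | intermediate
10 | (S)-tert-butyl(3-iodo-2-methylpropoxy)dimethylsilane | IC[C@@H](C)CO[Si](C)(C)C(C)(C)C | intermediate
11 | 1-(trimethylsilyl)propyne | CC#C[Si](C)(C)C | starting material
12 | 3-lithio-1-(trimethylsilyl)propyne | [Li]CC#C[Si](C)(C)C | intermediate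
13 | (R)-tert-butyldimethyl{[2-methyl-6-(trimethylsilyl)hex-5-yn-1-yl]oxy}silane | C[Si](C)(C)C#CCC[C@@H](C)CO[Si](C)(C)C(C)(C)C | intermediate
14 | (R)-tert-butyldimethyl[(2-methylhex-5-yn-1-yl)oxy]silane | C#CCC[C@@H](C)CO[Si](C)(C)C(C)(C)C | intermediate
15 | lithium acetylide of 14 | [Li]C#CCC[C@@H](C)CO[Si](C)(C)C(C)(C)C | intermediate
16 | lithium (R)-6-(tert-butyldimethylsilyloxy)-5-methylhex-1-yn-1-olate | [Li]OC#CCC[C@@H](C)CO[Si](C)(C)C(C)(C)C | intermediate
17 | (R)-6-(tert-butyldimethylsilyloxy)-5-methyl-1-(triisopropylsilyloxy)hex-1-yne | CC(C)[Si](C(C)C)(C(C)C)OC#CCC[C@@H](C)CO[Si](C)(C)C(C)(C)C | intermediate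
18 | 2-(trimethylsilyl)ethyl 4-allyl-7-[(R)-4-(tert-butyldimethylsilyloxy)-3-methylbutyl]-3-oxo-8-(triisopropylsilyloxy)-2-oxabicyclo[2.2.2]octa-5,7-diene-6-carboxylate | O=C1OC2C(C(=O)OCC[Si](C)(C)C)=CC1(CC=C)C(O[Si](C(C)C)(C(C)C)C(C)C)=C2CC[C@@H](C)CO[Si](C)(C)C(C)(C)C | intermediate
19 | 2-(trimethylsilyl)ethyl 3-allyl-5-[(R)-4-(tert-butyldimethylsilyloxy)-3-methylbutyl]-4-(triisopropylsilyloxy)benzoate | C=CCc1cc(C(=O)OCC[Si](C)(C)C)cc(CC[C@@H](C)CO[Si](C)(C)C(C)(C)C)c1O[Si](C(C)C)(C(C)C)C(C)C | intermediate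
20 | methacrolein | CC(=C)C=O | starting material
21 | 2-(trimethylsilyl)ethyl 3-[(R)-4-(tert-butyldimethylsilyloxy)-3-methylbutyl]-5-[(E)-3-methyl-4-oxobut-2-en-1-yl]-4-(triisopropylsilyloxy)benzoate | C/C(=C\Cc1cc(C(=O)OCC[Si](C)(C)C)cc(CC[C@@H](C)CO[Si](C)(C)C(C)(C)C)c1O[Si](C(C)C)(C(C)C)C(C)C)C=O | intermediate
22 | 2-(trimethylsilyl)ethyl 3-[(R)-4-(tert-butyldimethylsilyloxy)-3-methylbutyl]-5-[(E)-4-hydroxy-3-methylbut-2-en-1-yl]-4-(triisopropylsilyloxy)benzoate | C/C(=C\Cc1cc(C(=O)OCC[Si](C)(C)C)cc(CC[C@@H](C)CO[Si](C)(C)C(C)(C)C)c1O[Si](C(C)C)(C(C)C)C(C)C)CO | intermediate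
23 | 2-(trimethylsilyl)ethyl 3-[(E)-4-(tert-butyldiphenylsilyloxy)-3-methylbut-2-en-1-yl]-5-[(R)-4-(tert-butyldimethylsilyloxy)-3-methylbutyl]-4-(triisopropylsilyloxy)benzoate | C/C(=C\Cc1cc(C(=O)OCC[Si](C)(C)C)cc(CC[C@@H](C)CO[Si](C)(C)C(C)(C)C)c1O[Si](C(C)C)(C(C)C)C(C)C)CO[Si](c2ccccc2)(c2ccccc2)C(C)(C)C | intermediate
24 | 2-(trimethylsilyl)ethyl 3-[(E)-4-(tert-butyldiphenylsilyloxy)-3-methylbut-2-en-1-yl]-5-[(R)-4-hydroxy-3-methylbutyl]-4-(triisopropylsilyloxy)benzoate | C/C(=C\Cc1cc(C(=O)OCC[Si](C)(C)C)cc(CC[C@@H](C)CO)c1O[Si](C(C)C)(C(C)C)C(C)C)CO[Si](c2ccccc2)(c2ccccc2)C(C)(C)C | intermediate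
25 | 2-methylbut-3-yn-2-ol | CC(C)(O)C#C | starting material
26 | triethyl[(2-methylbut-3-yn-2-yl)oxy]silane | CC[Si](CC)(CC)OC(C)(C)C#C | intermediate
27 | chlorobis(cyclopentadienyl)[(E)-3-methyl-3-(triethylsilyloxy)but-1-en-1-yl]zirconium | Cl[Zr](/C=C/C(C)(C)O[Si](CC)(CC)CC)(C1C=CC=C1)C1C=CC=C1 | intermediate
28 | (E)-triethyl[(4-iodo-2-methylbut-3-en-2-yl)oxy]silane | I/C=C/C(C)(C)O[Si](CC)(CC)CC | intermediate
29 | 2-(trimethylsilyl)ethyl 3-[(E)-4-(tert-butyldiphenylsilyloxy)-3-methylbut-2-en-1-yl]-5-[(R)-3-methyl-4-oxobutyl]-4-(triisopropylsilyloxy)benzoate | C/C(=C\Cc1cc(C(=O)OCC[Si](C)(C)C)cc(CC[C@@H](C)C=O)c1O[Si](C(C)C)(C(C)C)C(C)C)CO[Si](c2ccccc2)(c2ccccc2)C(C)(C)C | intermediate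
30 | 2-(trimethylsilyl)ethyl 3-[(E)-4-(tert-butyldiphenylsilyloxy)-3-methylbut-2-en-1-yl]-5-[(3R,5E)-4-hydroxy-3,7-dimethyl-7-(triethylsilyloxy)oct-5-en-1-yl]-4-(triisopropylsilyloxy)benzoate | C/C(=C\Cc1cc(C(=O)OCC[Si](C)(C)C)cc(CC[C@@H](C)C(O)/C=C/C(C)(C)O[Si](CC)(CC)CC)c1O[Si](C(C)C)(C(C)C)C(C)C)CO[Si](c2ccccc2)(c2ccccc2)C(C)(C)C | intermediate
31 | 2-(trimethylsilyl)ethyl 3-[(E)-4-(tert-butyldiphenylsilyloxy)-3-methylbut-2-en-1-yl]-5-[(3R,5E)-3,7-dimethyl-4-oxo-7-(triethylsilyloxy)oct-5-en-1-yl]-4-(triisopropylsilyloxy)benzoate | C/C(=C\Cc1cc(C(=O)OCC[Si](C)(C)C)cc(CC[C@@H](C)C(=O)/C=C/C(C)(C)O[Si](CC)(CC)CC)c1O[Si](C(C)C)(C(C)C)C(C)C)CO[Si](c2ccccc2)(c2ccccc2)C(C)(C)C | intermediate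
32 | 4-hydroxy-3-[(E)-4-hydroxy-3-methylbut-2-en-1-yl]-5-[(3R,5E)-7-hydroxy-3,7-dimethyl-4-oxooct-5-en-1-yl]benzoic acid | C/C(=C\Cc1cc(C(=O)O)cc(CC[C@@H](C)C(=O)/C=C/C(C)(C)O)c1O)CO | target

**Step count**
Total: 20 steps. Longest linear sequence: 15 steps (steps 4–9, 10, 11–14, 17–20).

**Steps most likely to fail**

1. Step 10 (the labelled step). What may go wrong: silyl migration from oxygen to carbon in the ynol ether or its protonolysis before the first C–C bond forms; closure of the zwitterion at C5 to a cyclobutene instead of at the allyl-bearing C3; stalling of the second bond formation at the substituted C3. The fallback uses known arene chemistry without a pyrone; it sets out from alcohol 9 and comes back at arene 19. Alcohol 9 is oxidised (Swern) to (S)-3-(tert-butyldimethylsilyloxy)-2-methylpropanal F1, which is methylenated at once (Ph3P=CH2, THF, −78 to 0 °C) to (R)-tert-butyldimethyl[(2-methylbut-3-en-1-yl)oxy]silane F2 and hydroborated with 9-BBN-H to 9-[(R)-4-(tert-butyldimethylsilyloxy)-3-methylbutyl]-9-borabicyclo[3.3.1]nonane F3. Commercial 4-hydroxy-3-iodobenzoic acid (O=C(O)c1ccc(O)c(I)c1) is esterified with 2-(trimethylsilyl)ethanol (DCC, DMAP cat.) to 2-(trimethylsilyl)ethyl 4-hydroxy-3-iodobenzoate F4, then O-allylated (allyl bromide, K2CO3, acetone) to 2-(trimethylsilyl)ethyl 4-(allyloxy)-3-iodobenzoate F5. Aromatic Claisen rearrangement (N,N-diethylaniline, 190 °C) into the only free ortho position should give 2-(trimethylsilyl)ethyl 3-allyl-4-hydroxy-5-iodobenzoate F6, which is silylated (i-Pr3SiOTf, 2,6-lutidine) to 2-(trimethylsilyl)ethyl 3-allyl-5-iodo-4-(triisopropylsilyloxy)benzoate F7. B-alkyl Suzuki–Miyaura coupling of F3 with F7 (PdCl2(dppf), aq. K3PO4, THF/DMF, 50 °C) should then give 19.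

2. Step 9. What may go wrong: incomplete oxygen transfer from the peroxide to the acetylide; silylation of the ambident ynolate on carbon (silylketene) instead of oxygen; hydrolysis of the ynol ether during isolation. The fallback reaches the same ynolate by ester homologation; it sets out from iodide 10 and comes back at siloxyalkyne 17. Iodide 10 alkylates the lithium enolate of ethyl acetate (LiN(i-Pr)2, THF/DMPU, −78 to −30 °C) to give ethyl (R)-5-(tert-butyldimethylsilyloxy)-4-methylpentanoate F8. Kowalski ester homologation (CH2Br2 and lithium 2,2,6,6-tetramethylpiperidide at −78 °C, then LiN(SiMe3)2) converts it into lithium (R)-1,1-dibromo-6-(tert-butyldimethylsilyloxy)-5-methylhex-1-en-2-olate F9. n-BuLi then effects bromine–lithium exchange and 1,2-shift of the alkyl group to give lithium ynolate 16, which is silylated with i-Pr3SiOTf as in step 9 to give 17.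

3. Step 11. What may go wrong: migration of the allyl double bond into conjugation with the arene through ruthenium hydride species; homodimerisation of the allylarene; low turnover with the 1,1-disubstituted enal. The fallback replaces metathesis by cleavage and olefination; it sets out from arene 19 and comes back at enal 21. Lemieux–Johnson cleavage of the terminal alkene (OsO4 cat., NaIO4, 2,6-lutidine, dioxane/water) gives 2-(trimethylsilyl)ethyl 3-[(R)-4-(tert-butyldimethylsilyloxy)-3-methylbutyl]-5-(2-oxoethyl)-4-(triisopropylsilyloxy)benzoate F10. Wittig olefination with the stabilised ylide 2-(triphenylphosphoranylidene)propanal (toluene, 80 °C) is (E)-selective and should give 21.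

**Further compounds**
F1 | step 10 | (S)-3-(tert-butyldimethylsilyloxy)-2-methylpropanal | O=C[C@@H](C)CO[Si](C)(C)C(C)(C)C
F2 | step 10 | (R)-tert-butyldimethyl[(2-methylbut-3-en-1-yl)oxy]silane | C=C[C@@H](C)CO[Si](C)(C)C(C)(C)C
F3 | step 10 | 9-[(R)-4-(tert-butyldimethylsilyloxy)-3-methylbutyl]-9-borabicyclo[3.3.1]nonane | B1(CC[C@@H](C)CO[Si](C)(C)C(C)(C)C)C2CCCC1CCC2
F4 | step 10 | 2-(trimethylsilyl)ethyl 4-hydroxy-3-iodobenzoate | C[Si](C)(C)CCOC(=O)c1ccc(O)c(I)c1
F5 | step 10 | 2-(trimethylsilyl)ethyl 4-(allyloxy)-3-iodobenzoate | C=CCOc1ccc(C(=O)OCC[Si](C)(C)C)cc1I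
F6 | step 10 | 2-(trimethylsilyl)ethyl 3-allyl-4-hydroxy-5-iodobenzoate | C=CCc1cc(C(=O)OCC[Si](C)(C)C)cc(I)c1O
F7 | step 10 | 2-(trimethylsilyl)ethyl 3-allyl-5-iodo-4-(triisopropylsilyloxy)benzoate | C=CCc1cc(C(=O)OCC[Si](C)(C)C)cc(I)c1O[Si](C(C)C)(C(C)C)C(C)C
F8 | step 9 | ethyl (R)-5-(tert-butyldimethylsilyloxy)-4-methylpentanoate | CCOC(=O)CC[C@@H](C)CO[Si](C)(C)C(C)(C)C
F9 | step 9 | lithium (R)-1,1-dibromo-6-(tert-butyldimethylsilyloxy)-5-methylhex-1-en-2-olate | [Li]OC(=C(Br)Br)CC[C@@H](C)CO[Si](C)(C)C(C)(C)C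
F10 | step 11 | 2-(trimethylsilyl)ethyl 3-[(R)-4-(tert-butyldimethylsilyloxy)-3-methylbutyl]-5-(2-oxoethyl)-4-(triisopropylsilyloxy)benzoate | O=CCc1cc(C(=O)OCC[Si](C)(C)C)cc(CC[C@@H](C)CO[Si](C)(C)C(C)(C)C)c1O[Si](C(C)C)(C(C)C)C(C)C
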